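**Strategy.** The cyclohexane fused to the gem-dimethylcyclopropane (ring carbons C1–C6) is the carane ring of (+)-3-carene. Its C3–C4 bond (C3 = quaternary carbon bearing the aryl-ether oxygen, C4 = the CH bearing the secondary methyl) is the carene double bond. A Claisen rearrangement fixes C2 and ozonolysis cuts C3=C4. The key step closes that bond again: hydrogen-atom transfer to a vinyl group creates the C4 methyl and a C4 radical, which adds 6-exo to C3 of a cyclopentane-1,3-dione and gives a tricyclic enone. A quinone-methide Michael/oxa-Michael annulation then builds the bridged benzoxepine ring; deoxygenation and double formylation complete the target.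

Key step: step 6

Numbering used below (carane numbering, kept for every intermediate): C1 and C6 = cyclopropane CH carbons; C7 = CMe2; C2 = ring-fusion CH; C3 = carbon that becomes the O-bearing quaternary centre; C4 = carbon that becomes CH–CH3; C5 = CH2; C10 = the carene methyl carbon (a cyclopentane CH2 in the target); C11 = the other cyclopentane CH2; C12 = the methyl-bearing quaternary carbon; C1′ = benzylic CH.

Assumption: commercial (+)-3-carene is the (1S,6R) enantiomer; its C1/C6 configuration matches the target only when the carene methyl is mapped onto C10 and not onto the C4 methyl.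

**Step 1**
Reactants: 1 (+)-3-carene
Product: 3 trans-car-2-en-4-ol, via allylic hydroperoxide 2 (not isolated)
Conditions: O2, hν (visible), tetraphenylporphyrin (cat.), CH2Cl2, 0 °C; then PPh3, 0 °C → rt; chromatography
Reagents that add atoms: oxygen, O=O
Why: Schenck ene reaction: singlet oxygen adds to C4 of the trisubstituted alkene on the face away from the gem-dimethylcyclopropane while taking the allylic hydrogen from C2, so that after phosphine reduction the C4 hydroxyl is trans to the cyclopropane, and the secondary alcohol is separated from the regioisomeric allylic alcohols that the ene reaction is also expected to give.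

**Step 2**
Reactants: 3 trans-car-2-en-4-ol; 4 triethyl orthopropionate
Product: 5 ethyl 2-(car-3-en-2-yl)propanoate (side chain at C2 trans to the cyclopropane)
Conditions: 4 (excess), EtCO2H (cat.), 140 °C, EtOH distilled off
Reagents that add atoms: none
Why: Johnson–Claisen rearrangement: the ketene acetal formed on the C4 oxygen transfers the propanoate carbon suprafacially to C2, so the new C2–C12 bond stands on the face the oxygen occupied (trans to the cyclopropane) and the C3=C4 alkene is restored; C12 forms as an epimer mixture, which is harmless because C12 is enolised in step 9.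

**Step 3**
Reactants: 5 ethyl 2-(car-3-en-2-yl)propanoate
Product: 7 keto aldehyde ester, via secondary ozonide 6 (not isolated)
Conditions: O3, CH2Cl2, −78 °C; then Me2S, −78 °C → rt
Reagents that add atoms: ozone, [O-][O+]=O
Why: Ozonolysis with reductive work-up cleaves the only alkene, C3=C4, to the C3 methyl ketone and the C4 aldehyde and leaves the cyclopropane and the C2 stereocentre untouched.

**Step 4**
Reactants: 7 keto aldehyde ester
Product: 8 keto ester alkene
Conditions: Ph3PCH3Br, KN(SiMe3)2, THF, 0 °C; then 7, −78 → 0 °C
Reagents that add atoms: methyltriphenylphosphonium bromide, C[P+](c1ccccc1)(c1ccccc1)c1ccccc1.[Br-]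
Why: Wittig methylenation: one equivalent of the non-stabilised ylide at low temperature reacts with the aldehyde much faster than with the hindered methyl ketone or the ester, and no stereocentre is formed.

**Step 5**
Reactants: 8 keto ester alkene
Product: 9 4-[cis-2,2-dimethyl-3-(prop-2-enyl)cyclopropyl]-5-methylcyclopentane-1,3-dione
Conditions: LiN(iPr)2 (1.3 equiv), THF, −78 °C → rt; then aq. HCl
Reagents that add atoms: none
Why: Intramolecular Claisen (Dieckmann-type) condensation: the amide base removes a proton of the C10 methyl under kinetic control, which leaves the enolisable C2 stereocentre alone, and the enolate acylates on the ester carbon C11 to close the five-membered 1,3-dione.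

**Step 6**
Reactants: 9 cyclopentane-1,3-dione with the vinyl-bearing cyclopropyl arm
Product: 11 tricyclic enone, via ketol 10 (not isolated)
Conditions: Fe(acac)3 (30 mol %), PhSiH3, EtOH/ethylene glycol, 60 °C; then p-TsOH·H2O (cat.), toluene, 50 °C
Reagents that add atoms: none
Why: An iron hydride formed from Fe(acac)3 and PhSiH3 transfers a hydrogen atom to the terminal carbon of the vinyl group, which creates the C4 methyl and a secondary radical at C4; this nucleophilic radical adds to C3 of the enolised dione (as enone β-carbon or carbonyl carbon, both tautomers leading to the same product), the intermediate radical is reduced and protonated to the cis-fused ketol 10, and acid dehydrates 10 to enone 11. The closest known reaction types are the hydrogen-atom-transfer-initiated Giese (reductive olefin) coupling and the hydrogen-atom-transfer-initiated radical cyclisation of alkenes onto ketones of 1,3-diketones. The only ring closed is the six-membered carbocycle C1–C6, by 6-exo-trig attack at C3, the only acceptor carbon within reach. Of the two stereocentres formed, C3 (hydroxyl cis to C2–H) is lost on dehydration, and C4 is under substrate control: in the chair-like transition state, whose tether is held by the cis-cyclopropane and the C2 stereocentre, the methyl on the radical carbon takes the pseudo-equatorial position pointing away from the five-membered ring, which places it cis to the cyclopropane and trans to C10. The step needs Markovnikov hydrogen-atom transfer to the monosubstituted alkene in preference to the electron-poor enol double bond, and it must avoid a cyclopropylcarbinyl radical: the radical centre is two bonds away from the cyclopropane, so ring opening is not available, and the acid is kept catalytic so that the γ-positions C2 and C4 of 11 are not epimerised.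

**Step 7**
Reactants: 12 3,5-bis(benzyloxy)phenol; 13 3-methylbutanal
Product: 14 3,5-bis(benzyloxy)-2-(1-hydroxy-3-methylbutyl)phenol (racemic)
Conditions: 12, EtMgBr, Et2O, 0 °C; solvent changed to toluene; 13, rt; aq. NH4Cl
Reagents that add atoms: none
Why: Ortho-selective hydroxyalkylation of a bromomagnesium phenoxide: magnesium binds the aldehyde and delivers it through a six-membered chelate to one of the two equivalent ortho positions; the carbinol is racemic, which is of no consequence because this carbon becomes planar in 16.

**Step 8**
Reactants: 14 o-hydroxybenzyl alcohol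
Product: 15 3,5-bis(benzyloxy)-2-[3-methyl-1-(phenylsulfonyl)butyl]phenol (racemic)
Conditions: PhSO2Na, HCO2H, H2O/CH2Cl2, rt
Reagents that add atoms: sodium benzenesulfinate, [Na+].[O-]S(=O)c1ccccc1
Why: Acid ionises the electron-rich o-hydroxybenzyl alcohol (through the quinone methide) and the sulfinate captures the benzylic carbon at sulfur, which gives a storable sulfone that releases the quinone methide again with base.

**Step 9**
Reactants: 11 tricyclic enone; 15 sulfone
Product: 18 bridged ketone (dibenzyl ether), via quinone methide 16 (not isolated), via Michael adduct 17 (not isolated)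
Conditions: 11, LiN(iPr)2, THF, −78 °C; add lithium phenoxide of 15 (from LiN(SiMe3)2, THF, −78 °C); −78 → 0 °C; then MeOH, Et3N, rt
Reagents that add atoms: none
Why: Kinetic deprotonation of 11 at C12 gives the cross-conjugated lithium dienolate, the lithium phenoxide of 15 loses sulfinate to give quinone methide 16, and Michael addition occurs on the dienolate face opposite to C1 (setting C12 with its methyl cis to C1) through an endo, lithium-bridged arrangement in which the aryl ring of the (E)-quinone methide lies under the five-membered ring and the isobutyl group points outward (setting C1′); after protonation the phenol adds to C3 of the enone (oxa-Michael) from the only face its tether allows, which gives the cis ring fusion at C2–C3.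

**Step 10**
Reactants: 18 bridged ketone
Product: 19 C11 alcohol
Conditions: NaBH4, MeOH/THF, 0 °C
Reagents that add atoms: none
Why: Borohydride reduces the only carbonyl group; the new carbinol centre at C11 forms as a mixture and is removed in step 12.

**Step 11**
Reactants: 19 C11 alcohol
Product: 20 C11 S-methyl xanthate
Conditions: NaH, CS2, THF, 0 °C → rt; then MeI
Reagents that add atoms: carbon disulfide, S=C=S; iodomethane, CI
Why: Xanthate formation: the sodium alkoxide adds to carbon disulfide and the dithiocarbonate salt is S-methylated.

**Step 12**
Reactants: 20 xanthate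
Product: 21 deoxygenated dibenzyl ether
Conditions: Bu3SnH, AIBN (cat.), toluene, 110 °C
Reagents that add atoms: none
Why: Barton–McCombie deoxygenation: the stannyl radical attacks the thiocarbonyl sulfur, the C11–O bond breaks, and the secondary C11 radical, which has neither a β leaving group nor an adjacent cyclopropane, takes hydrogen from the stannane.

**Step 13**
Reactants: 21 dibenzyl ether
Product: 22 diphenol
Conditions: H2 (1 atm), Pd/C, EtOAc/EtOH, rt
Reagents that add atoms: none
Why: Hydrogenolysis cleaves the two benzyl ethers, whereas the tertiary alkyl aryl ether, the benzylic C–C bond and the unactivated cyclopropane are expected to be inert at ambient pressure.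

**Step 14**
Reactants: 22 diphenol
Product: 23 target CNP0202714.1
Conditions: Cl2CHOMe, TiCl4, CH2Cl2, −78 → 0 °C; then H2O
Reagents that add atoms: dichloromethyl methyl ether, COC(Cl)Cl; water, O
Why: Rieche formylation: the two remaining aromatic CH positions are each ortho or para to all three oxygens and ortho to a titanium-bound phenoxide, so both are formylated, and hydrolysis of the chloro(methoxy)methyl groups gives the two aldehydes without touching any stereocentre.

**Compound list**

1 | (+)-3-carene, (1S,6R)-3,7,7-trimethylbicyclo[4.1.0]hept-3-ene | CC1=CC[C@@H]2[C@H](C1)C2(C)C | starting material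
2 | (1S,4R,6R)-4-hydroperoxy-3,7,7-trimethylbicyclo[4.1.0]hept-2-ene (OOH trans to the cyclopropane) | CC1=C[C@H]2[C@@H](C[C@H]1OO)C2(C)C | intermediate
3 | trans-car-2-en-4-ol, (1S,4R,6R)-3,7,7-trimethylbicyclo[4.1.0]hept-2-en-4-ol (OH trans to the cyclopropane) | CC1=C[C@H]2[C@@H](C[C@H]1O)C2(C)C | intermediate
4 | triethyl orthopropionate (1,1,1-triethoxypropane) | CCC(OCC)(OCC)OCC | starting material
5 | ethyl 2-[(1R,2R,6R)-3,7,7-trimethylbicyclo[4.1.0]hept-3-en-2-yl]propanoate (C2 side chain trans to the cyclopropane; both epimers at the propanoate α-carbon C12) | CCOC(=O)C(C)[C@@H]1C(C)=CC[C@@H]2[C@H]1C2(C)C | intermediate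
6 | secondary ozonide of 5 (1,2,4-trioxolane spanning C3 and C4) | CCOC(=O)C(C)[C@H]1[C@H]2[C@@H](CC3OOC1(C)O3)C2(C)C | intermediate
7 | ethyl 3-[cis-2,2-dimethyl-3-(2-oxoethyl)cyclopropyl]-2-methyl-4-oxopentanoate (cyclopropane and C2 configured as in 5) | CCOC(=O)C(C)[C@H](C(C)=O)[C@H]1[C@@H](CC=O)C1(C)C | intermediate
8 | ethyl 3-[cis-2,2-dimethyl-3-(prop-2-enyl)cyclopropyl]-2-methyl-4-oxopentanoate | CCOC(=O)C(C)[C@H](C(C)=O)[C@H]1[C@@H](CC=C)C1(C)C | intermediate
9 | 4-[cis-2,2-dimethyl-3-(prop-2-enyl)cyclopropyl]-5-methylcyclopentane-1,3-dione (drawn as the diketone; present largely as enol; epimers at the methyl-bearing carbon) | CC1C(=O)CC(=O)[C@@H]1[C@H]1[C@@H](CC=C)C1(C)C | intermediate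
10 | tricyclic ketol: C3–C4 bond closed; C3–OH cis to C2–H (cis ring fusion); C4–CH3 cis to the cyclopropane; C11 ketone | O[C@]12CC(=O)C(C)[C@H]1[C@H]1[C@@H](C[C@@H]2C)C1(C)C | intermediate
11 | tricyclic enone: cyclopent-2-enone (C3=C10–C11=O; C12 carries H and CH3) fused at C2–C3 to the carane ring; C4–CH3 and C2–H cis to the cyclopropane | CC1C(=O)C=C2[C@@H]1[C@H]1[C@@H](C[C@@H]2C)C1(C)C | intermediate
12 | 3,5-bis(benzyloxy)phenol | Oc1cc(OCc2ccccc2)cc(OCc2ccccc2)c1 | starting material
13 | 3-methylbutanal (isovaleraldehyde) | CC(C)CC=O | starting material
14 | 3,5-bis(benzyloxy)-2-(1-hydroxy-3-methylbutyl)phenol (racemic) | CC(C)CC(O)c1c(O)cc(OCc2ccccc2)cc1OCc1ccccc1 | intermediate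
15 | 3,5-bis(benzyloxy)-2-[3-methyl-1-(phenylsulfonyl)butyl]phenol (racemic) | CC(C)CC(c1c(O)cc(OCc2ccccc2)cc1OCc1ccccc1)S(=O)(=O)c1ccccc1 | intermediate
16 | (6E)-3,5-bis(benzyloxy)-6-(3-methylbutylidene)cyclohexa-2,4-dien-1-one (o-quinone methide) | CC(C)C/C=C1/C(=O)C=C(OCc2ccccc2)C=C1OCc1ccccc1 | intermediate
17 | Michael adduct: enone 11 carrying on C12 (methyl cis to C1) the 1-[2,4-bis(benzyloxy)-6-hydroxyphenyl]-3-methylbutyl group, C1′ configured as in the target | CC(C)C[C@@H](c1c(O)cc(OCc2ccccc2)cc1OCc1ccccc1)[C@@]1(C)C(=O)C=C2[C@@H]1[C@H]1[C@@H](C[C@@H]2C)C1(C)C | intermediate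
18 | bridged ketone: target skeleton with C11 ketone, benzyl ethers on both phenols and no formyl groups | CC(C)C[C@H]1c2c(OCc3ccccc3)cc(OCc3ccccc3)cc2O[C@]23CC(=O)[C@@]1(C)[C@H]2[C@H]1[C@@H](C[C@@H]3C)C1(C)C | intermediate
19 | C11 alcohol of 18 (epimer mixture at C11) | CC(C)C[C@H]1c2c(OCc3ccccc3)cc(OCc3ccccc3)cc2O[C@]23CC(O)[C@@]1(C)[C@H]2[C@H]1[C@@H](C[C@@H]3C)C1(C)C | intermediate
20 | C11 O-alkyl S-methyl dithiocarbonate (xanthate) of 19 | CC(C)C[C@H]1c2c(OCc3ccccc3)cc(OCc3ccccc3)cc2O[C@]23CC(OC(=S)SC)[C@@]1(C)[C@H]2[C@H]1[C@@H](C[C@@H]3C)C1(C)C | intermediate
21 | dibenzyl ether of the bis-deformyl target (C11 = CH2) | CC(C)C[C@H]1c2c(OCc3ccccc3)cc(OCc3ccccc3)cc2O[C@]23CC[C@@]1(C)[C@H]2[C@H]1[C@@H](C[C@@H]3C)C1(C)C | intermediate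
22 | bis-deformyl target (diphenol) | CC(C)C[C@H]1c2c(O)cc(O)cc2O[C@]23CC[C@@]1(C)[C@H]2[C@H]1[C@@H](C[C@@H]3C)C1(C)C | intermediate
23 | CNP0202714.1 | CC(C)C[C@H]1c2c(O)c(C=O)c(O)c(C=O)c2O[C@]23CC[C@@]1(C)[C@H]2[C@H]1[C@@H](C[C@@H]3C)C1(C)C | target

**Step count.** Total: 14 steps. Longest linear sequence: 12 steps (steps 1–6 and 9–14, from (+)-3-carene); steps 7 and 8 prepare the aryl fragment.

**Steps most likely to fail, with fallbacks**

Step 6 (key step). The acidic enolised dione may consume the iron hydride, hydrogen-atom transfer may simply reduce the vinyl group, a 1,5-hydrogen shift from C2 may outrun cyclisation, or the C4 methyl may form with poor selectivity. The fallback sets out from dione 9. Triflation (Tf2O, 2,6-lutidine, CH2Cl2, −78 °C) should give, after separation from its regioisomer, the vinylogous triflate F1 (triflate on C3, ketone on C11). An intramolecular Heck reaction (Pd(OAc)2, PPh3, Et3N, MeCN, 80 °C) then closes the same C3–C4 bond by 6-exo carbopalladation of the vinyl group and β-hydride elimination, giving the dienone F2 with an exocyclic methylene on C4. Hydrogenation of this 1,1-disubstituted alkene (H2, RhCl(PPh3)3, benzene) from the face away from the gem-dimethylcyclopropane should place the C4 methyl cis to the cyclopropane, and the route is rejoined at enone 11.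

Step 9. The union may show poor control at C1′ (exo instead of endo approach, or reaction through the (Z)-quinone methide), the enolate may be O-alkylated, the quinone methide may oligomerise, or the reversible oxa-Michael closure may not go to completion. The fallback sets out from enone 11 and diol 14. Enone 11 is converted (LiN(iPr)2; t-BuMe2SiCl, THF, −78 °C) into the cross-conjugated silyl dienol ether F3, and 14 is ionised to quinone methide 16 with a catalytic Brønsted acid (diphenyl phosphate, CH2Cl2, −40 °C). The Mukaiyama–Michael addition runs through an open transition state, which is expected to answer a topicity problem of the lithium-bridged addition. Loss of the silyl group gives phenol 17, which is closed to 18 with Et3N in MeOH as in step 9.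

Step 2. The allylic alcohol, which is conjugated to the cyclopropane, may ionise under the hot, weakly acidic conditions (cyclopropane opening to p-menthane-type dienes, aromatisation) before the ketene acetal forms. The fallback sets out from alcohol 3. Acylation (EtCOCl, pyridine, DMAP, CH2Cl2) gives the propanoate F4. Ireland–Claisen rearrangement (LiN(iPr)2, Me3SiCl, THF, −78 °C → rt; then dilute acid) transfers the same carbon to the same face of C2 under basic conditions and gives the carboxylic acid F5. Esterification (EtI, K2CO3, DMF) rejoins the route at ester 5.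

**Further compounds**

F1 | step 6 | 3-triflyloxycyclopent-2-enone from 9 (triflate on C3, ketone on C11, cyclopropyl arm on C2) | CC1C(=O)C=C(OS(=O)(=O)C(F)(F)F)[C@@H]1[C@H]1[C@@H](CC=C)C1(C)C
F2 | step 6 | tricyclic dienone with exocyclic methylene on C4 (C4=CH2, C3=C10, C11 ketone) | CC1C(=O)C=C2[C@@H]1[C@H]1[C@@H](CC2=C)C1(C)C
F3 | step 9 | tert-butyldimethylsilyl dienol ether of 11 (C11–OSi, C11=C12 and C3=C10 double bonds) | CC1=C(O[Si](C)(C)C(C)(C)C)C=C2[C@@H]1[C@H]1[C@@H](C[C@@H]2C)C1(C)C
F4 | step 2 | trans-car-2-en-4-yl propanoate | CC1=C[C@H]2[C@@H](C[C@H]1OC(=O)CC)C2(C)C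
F5 | step 2 | 2-(car-3-en-2-yl)propanoic acid (C2 side chain trans to the cyclopropane) | OC(=O)C(C)[C@@H]1C(C)=CC[C@@H]2[C@H]1C2(C)C
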